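The readings were generated by integration for substances that don't exist.

The target in the amber flask has stopped rising, so the decision for the next step is whether any change at the time asked is worth making.

all flasks: substrate 0.020 M

|  | free catalyst | temperature | remark | time |
|---|---|---|---|---|
| amber | 20 µM | 100 °C | the very flask that is asked about, followed so far |  |
| green | 30 µM | 95 °C | run made earlier |  |
| flask | 20 µM | 100 °C |  | 2.0 h |

| run | time / min | target / % | substrate / % |
|---|---|---|---|
| amber | 8.00 | 15.7 | 13.5 |
| amber | 12.0 | 16.9 | 3.9 |
| amber | 20.0 | 18.1 | 2.1 |
| amber | 40.0 | 17.8 | 0.5 |
| amber | 60.0 | 18.2 | 0.5 |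
| amber | 90.0 | 17.6 | 0.5 |
| green | 0.417 | 4.9 | 94.5 |
| green | 1.33 | 11.3 | 78.1 |
| green | 2.00 | 15.0 | 66.0 |
| green | 3.00 | 18.2 | 49.7 |
| green | 5.00 | 22.4 | 26.1 |
| green | 6.00 | 22.4 | 16.8 |

(readings scatter by 1 percentage point)

- gamma: at 2.0 h raise the temperature by 20 K, then wait 2.0 h
- epsilon: at 2.0 h take out 90 % of the target then present, then wait 2.0 h
- zeta: at 2.0 h add free catalyst, 100 % of the amount charged, then wait 2.0 h
- alpha: change nothing and wait 2.0 h more

- percent here means substrate units held: one side product counts as two
- what is taken out of target is counted as made
- steps that have been proposed: substrate + free catalyst <-> catalyst intermediate; catalyst intermediate -> free catalyst + target; substrate + target -> side product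
- additions bring no volume worth counting

1. target, in percent of the substrate first charged, at 2.0 h
2. what to do for the largest gain in target; "none" if nothing gains more than 2 percentage points (gamma / epsilon / zeta / alpha / none)
3. target present, with what was taken out counted in, in percent of the substrate first charged, after gamma
4. target present, with what was taken out counted in, in percent of the substrate first charged, after epsilon

In the amber run the target reads 18.1 % at 20.0 min and 17.6 % at 90.0 min, and the four readings from 20.0 min on lie within their scatter of 1 percentage point. Their mean is 17.9 %. Multiplied by the charge, this reading gives 3.59 mM. I call that my stopping level, the c(target) at which the amber flask stands once its substrate reads near zero.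

Each proposed step that moves the target needs substrate, directly or through the catalyst intermediate, and the amber substrate reads 0.5 % at 90.0 min. Turned wholly into target, that reading adds 0.5 %, but an option must gain 2 points. So I commit to 17.9 % at 2.0 h and I leave the amber flask alone.

The forecast gives 18 % and chooses none, with 18.1 % after gamma and 18.3 % after epsilon. Its ground is: “The target stops rising once the substrate is gone”.

The amber flask gives 17.6 % at 2.0 h, 17.6 % after gamma and 17.6 % after epsilon, and the choice is none. The forecast held.

    substrate + free catalyst ⇌ catalyst intermediate (K = 32.4 M⁻¹, k = 1660 M⁻¹ s⁻¹, Ea = 41.0 kJ mol⁻¹, ΔH = −74.0 kJ mol⁻¹)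
    catalyst intermediate → free catalyst + target (k = 5.01 s⁻¹, Ea = 86.0 kJ mol⁻¹)
    substrate + target → side product (k = 0.703 M⁻¹ s⁻¹, Ea = 43.0 kJ mol⁻¹)
    (constants at 100 °C)

At 120 min the amber flask holds 0 % substrate, the limiting reagent, so the options find none to turn into target. The target stands low through the step of substrate + target to side product: the same run without that step ends at 100 %, not 17.6 %. As a concentration the amber flask ends at 3.53 mM, against my stopping level of 3.59 mM.

Now take the neighbour charged with 0.034 M substrate, all else held. The stopping level, carried over as a trial, gives 10.6 % of its charge. The computed neighbour gives 10.5 %, with 0 % substrate left.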